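**Plan**
- Retrosynthesis: the two MOM ethers are removed and the C4 ketone is taken back to a C4 methyl ether. The C ring is then cut at O1–C2 and C3–C4 in a retro-[4+2]. This works because O1–C8a–C4a–C4 is the oxa-diene of an ortho-quinone methide hidden in the A-ring salicylaldehyde, and C2–C3 with its 4-methoxyphenyl group is 4-vinylanisole.
- The aldehyde is cut further at the C6–prenyl bond (retro para-Claisen–Cope to the O-prenyl ether) and at the two MOM ethers, back to 2,4,6-trihydroxybenzaldehyde.
- Forward: the A ring is dressed first (bis-MOM, O-prenylation, Claisen–Cope). The C ring is then closed and the B ring attached in one three-component cycloaddition. Oxidation at C4 and MOM removal finish the route.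
- Stereochemistry: the only stereocentre of the target, C2 (S), is set in the cycloaddition by a chiral Brønsted acid. The transient C4 centre (2,4-cis) is erased by the oxidation.

Key step: step 4

Assumption: the sense of induction of the chiral acid in step 4 cannot be predicted with confidence, so the catalyst enantiomer that gives the (2S) adduct is fixed in a first screen (its mirror image would give the 2R series).

**Step 1**
Reactants: 1 2,4,6-trihydroxybenzaldehyde
Product: 2 2-hydroxy-4,6-bis(methoxymethoxy)benzaldehyde
Conditions: MOMCl (2.2 equiv), i-Pr2NEt (3 equiv), CH2Cl2, 0 °C → rt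
Reagents that add atoms: chloromethyl methyl ether (MOMCl), COCCl
Why: Base-mediated O-alkylation (Williamson-type) should take the para hydroxyl and one ortho hydroxyl, while the last ortho hydroxyl stays free because it is chelated to the formyl oxygen.

**Step 2**
Reactants: 2 2-hydroxy-4,6-bis(methoxymethoxy)benzaldehyde + 3 prenyl bromide (1-bromo-3-methylbut-2-ene)
Product: 4 2,4-bis(methoxymethoxy)-6-[(3-methylbut-2-en-1-yl)oxy]benzaldehyde
Conditions: K2CO3, DMF, rt → 40 °C
Reagents that add atoms: none
Why: Williamson ether synthesis, SN2 attack of the phenoxide on the primary allylic bromide; the MOM ethers and the non-enolisable aldehyde are inert to carbonate.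

**Step 3**
Reactants: 4 2,4-bis(methoxymethoxy)-6-[(3-methylbut-2-en-1-yl)oxy]benzaldehyde
Product: 7 6-hydroxy-2,4-bis(methoxymethoxy)-3-(3-methylbut-2-en-1-yl)benzaldehyde (prenyl between the two MOM ethers, para to the free OH), via ortho-dienone 5 (not isolated), via para-dienone 6 (not isolated)
Conditions: PhNEt2, 200 °C, Ar, sealed tube
Reagents that add atoms: none
Why: Tandem aromatic Claisen–Cope (para-Claisen) rearrangement: the first [3,3] shift puts a 1,1-dimethylallyl group on the only free ortho carbon (dienone 5), a Cope shift carries it, restored as a prenyl group, to the para carbon between the MOM ethers (dienone 6), and enolisation gives the formyl-chelated phenol, a sequence well established for the corresponding 2-acylphloroglucinol prenyl ethers.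

**Step 4**
Reactants: 7 6-hydroxy-2,4-bis(methoxymethoxy)-3-(3-methylbut-2-en-1-yl)benzaldehyde + 8 trimethyl orthoformate + 9 4-vinylanisole
Product: 12 (2S,4S)-4-methoxy-5,7-bis(methoxymethoxy)-2-(4-methoxyphenyl)-6-(3-methylbut-2-en-1-yl)-3,4-dihydro-2H-chromene (2,4-cis), via dimethyl acetal 10 (not isolated), via ortho-quinone methide 11 (not isolated)
Conditions: 8 (1.5 equiv), 9 (3 equiv), confined chiral imidodiphosphorimidate (IDPi) Brønsted acid (5 mol %), 5 Å MS, CH2Cl2, −60 → −40 °C
Reagents that add atoms: none
Why: Proposed new method: the acid first catalyses acetal exchange of 7 with 8 to the dimethyl acetal 10, whose ionisation with loss of methanol gives the O-protonated 4-methoxy ortho-quinone methide 11 as a tight ion pair with the chiral anion; the CH2 terminus of 9 then attacks the methide carbon (C3–C4) and the ring oxygen collapses on the developing p-methoxybenzylic cation (O1–C2) in a concerted but asynchronous inverse-electron-demand hetero-Diels–Alder reaction. The closest known reaction types are the racemic Lewis-acid-catalysed three-component coupling of salicylaldehydes, trimethyl orthoformate and styrenes to cis-4-methoxy-2-arylchromans and the chiral Brønsted acid catalysed [4+2] cycloadditions of ortho-quinone methides generated in situ with alkenes; merging the two on a free styrene is the new element. The dihydropyran (C) ring closes in the [4+2] mode, four atoms coming from the oxa-diene O1=C8a–C4a=C4 and two from the vinyl group, with C3–C4 formation running ahead of O1–C2 closure. C2 is set by the catalyst, whose anion is hydrogen-bonded to the quinone methide oxygen and shields one face of the oxa-diene in its confined pocket, and C4 follows from the endo approach of the anisyl ring, which should give the 2,4-cis isomer (C4 is oxidised in step 5, so only the facial selectivity at C2 reaches the target). Regiochemistry is secured by cation stabilisation, since the anisyl-bearing carbon can only end up on oxygen; chemoselectivity for 9 over the prenyl alkene, over Friedel–Crafts attack by the free A-ring position and over MOM exchange rests on the high nucleophilicity of 4-vinylanisole used in excess, the low temperature, the sieves that take up methanol and the confined catalyst pocket.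

**Step 5**
Reactants: 12 (2S,4S)-4-methoxy-5,7-bis(methoxymethoxy)-2-(4-methoxyphenyl)-6-(3-methylbut-2-en-1-yl)-3,4-dihydro-2H-chromene
Product: 13 (2S)-5,7-bis(methoxymethoxy)-2-(4-methoxyphenyl)-6-(3-methylbut-2-en-1-yl)-2,3-dihydro-4H-chromen-4-one
Conditions: DDQ (1.3 equiv), CH2Cl2/pH 7 phosphate buffer (10:1), 0 °C → rt
Reagents that add atoms: water, O
Why: DDQ oxidation of an electron-rich benzylic methyl ether (the manifold of oxidative PMB-ether cleavage): hydride abstraction from the pseudo-axial C4–H, activated by the geminal methoxy group and by O1 and the 5- and 7-oxygens in ortho/para positions, gives an oxocarbenium ion that water converts through the hemiketal into the ketone with loss of methanol, while C2 is not involved and the prenyl CH2, held near the ring plane by its two flanking MOM ethers, is less disposed to hydride loss.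

**Step 6**
Reactants: 13 (2S)-5,7-bis(methoxymethoxy)-2-(4-methoxyphenyl)-6-(3-methylbut-2-en-1-yl)-2,3-dihydro-4H-chromen-4-one
Product: 14 (2S)-5,7-dihydroxy-2-(4-methoxyphenyl)-6-(3-methylbut-2-en-1-yl)-2,3-dihydro-4H-chromen-4-one (6-prenyl-4'-O-methylnaringenin)
Conditions: HCl (ca. 1 M in MeOH), 0 °C → rt
Reagents that add atoms: none
Why: Acid-catalysed transacetalisation of the two aryl MOM ethers with methanol, the usual last step for prenylated flavanones; under dilute acid at room temperature neither cyclisation of the prenyl group onto a flanking phenol nor opening of the pyranone ring (the only path to racemisation at C2) is expected to compete.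

**Compound list**
1 | 2,4,6-trihydroxybenzaldehyde | O=Cc1c(O)cc(O)cc1O | starting material
2 | 2-hydroxy-4,6-bis(methoxymethoxy)benzaldehyde | O=Cc1c(O)cc(OCOC)cc1OCOC | intermediate
3 | prenyl bromide (1-bromo-3-methylbut-2-ene) | CC(C)=CCBr | starting material
4 | 2,4-bis(methoxymethoxy)-6-[(3-methylbut-2-en-1-yl)oxy]benzaldehyde | O=Cc1c(OCC=C(C)C)cc(OCOC)cc1OCOC | intermediate
5 | 2,4-bis(methoxymethoxy)-5-(2-methylbut-3-en-2-yl)-6-oxocyclohexa-1,3-diene-1-carbaldehyde (ortho-dienone, racemic at C5) | O=CC1=C(OCOC)C=C(OCOC)C(C(C)(C)C=C)C1=O | intermediate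
6 | 2,4-bis(methoxymethoxy)-3-(3-methylbut-2-en-1-yl)-6-oxocyclohexa-1,4-diene-1-carbaldehyde (para-dienone) | O=CC1=C(OCOC)C(CC=C(C)C)C(OCOC)=CC1=O | intermediate
7 | 6-hydroxy-2,4-bis(methoxymethoxy)-3-(3-methylbut-2-en-1-yl)benzaldehyde | O=Cc1c(O)cc(OCOC)c(CC=C(C)C)c1OCOC | intermediate
8 | trimethyl orthoformate | COC(OC)OC | starting material
9 | 4-vinylanisole (1-ethenyl-4-methoxybenzene) | COc1ccc(C=C)cc1 | starting material
10 | 2-(dimethoxymethyl)-3,5-bis(methoxymethoxy)-4-(3-methylbut-2-en-1-yl)phenol | COC(OC)c1c(O)cc(OCOC)c(CC=C(C)C)c1OCOC | intermediate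
11 | 6-(methoxymethylidene)-3,5-bis(methoxymethoxy)-4-(3-methylbut-2-en-1-yl)cyclohexa-2,4-dien-1-one (reacts as its O-protonated ion pair) | COC=C1C(=O)C=C(OCOC)C(CC=C(C)C)=C1OCOC | intermediate
12 | (2S,4S)-4-methoxy-5,7-bis(methoxymethoxy)-2-(4-methoxyphenyl)-6-(3-methylbut-2-en-1-yl)-3,4-dihydro-2H-chromene | COc1ccc([C@@H]2C[C@H](OC)c3c(cc(OCOC)c(CC=C(C)C)c3OCOC)O2)cc1 | intermediate
13 | (2S)-5,7-bis(methoxymethoxy)-2-(4-methoxyphenyl)-6-(3-methylbut-2-en-1-yl)-2,3-dihydro-4H-chromen-4-one | COc1ccc([C@@H]2CC(=O)c3c(cc(OCOC)c(CC=C(C)C)c3OCOC)O2)cc1 | intermediate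
14 | (2S)-5,7-dihydroxy-2-(4-methoxyphenyl)-6-(3-methylbut-2-en-1-yl)-2,3-dihydro-4H-chromen-4-one | COc1ccc([C@@H]2CC(=O)c3c(cc(O)c(CC=C(C)C)c3O)O2)cc1 | target

**Step count and risks**
Total step count: 6. Longest linear sequence: 6 steps (1 → 14).

Steps most likely to fail:

1. Step 4 (proposed new method). Facial selectivity at C2 may be eroded by a background pathway through a loosely bound ion pair. The quinone methide may also be consumed by Friedel–Crafts self-condensation with the electron-rich A ring, the MOM ethers may exchange with the liberated methanol, or the styrene may oligomerise cationically. The fallback uses known chemistry, sets out from 7 and comes back at 13. Compounds 7, 8 and 9 are combined under an achiral Lewis acid (Sc(OTf)3, 10 mol %, CH2Cl2, rt), the established racemic mode of this three-component cycloaddition, to give racemic cis-4-methoxy-5,7-bis(methoxymethoxy)-2-(4-methoxyphenyl)-6-(3-methylbut-2-en-1-yl)chromane F1. DDQ in wet CH2Cl2, as in step 5, should then give racemic 5,7-bis(methoxymethoxy)-2-(4-methoxyphenyl)-6-(3-methylbut-2-en-1-yl)chroman-4-one F2. Kinetic resolution by Ru(II)–TsDPEN asymmetric transfer hydrogenation (HCO2H/Et3N), using the catalyst enantiomer that reduces the (2R)-ketone faster, converts the unwanted antipode into (2R,4R)-5,7-bis(methoxymethoxy)-2-(4-methoxyphenyl)-6-(3-methylbut-2-en-1-yl)chroman-4-ol F3. The unreacted (2S)-ketone 13 is separated by chromatography.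

2. Step 5. Hydride abstraction at the benzylic–allylic CH2 of the prenyl group or at C2 may compete with that at C4, or the C4 oxocarbenium ion may lose a proton and be oxidised further to the flavone. The fallback sets out from 12 and comes back at 13. The 4-methoxy group is exchanged for hydroxyl by mild acid-catalysed solvolysis (PPTS, THF/H2O, rt) to give (2S)-5,7-bis(methoxymethoxy)-2-(4-methoxyphenyl)-6-(3-methylbut-2-en-1-yl)chroman-4-ol F4 as a mixture of C4 epimers. This benzylic alcohol is then oxidised without a hydride-abstracting quinone (Dess–Martin periodinane, NaHCO3, CH2Cl2, 0 °C) to 13.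

3. Step 3. The ortho-dienone may enolise before the Cope shift and give the ortho 1,1-dimethylallyl isomer, the allyl unit may be lost at 200 °C, or the formyl group may degrade thermally. The fallback replaces the sigmatropic route by a cross-coupling; it sets out from 2 and comes back at 7. The free phenol is silylated (TIPSOTf, 2,6-lutidine, CH2Cl2) to 2,4-bis(methoxymethoxy)-6-[(triisopropylsilyl)oxy]benzaldehyde F5. Iodination (NIS, cat. TFA, MeCN, 0 °C) should be steered by the bulky silyl ether to the carbon between the two MOM ethers, giving 3-iodo-2,4-bis(methoxymethoxy)-6-[(triisopropylsilyl)oxy]benzaldehyde F6. Stille coupling with tributyl(3-methylbut-2-en-1-yl)stannane (Pd(PPh3)4, DMF, 90 °C) gives 2,4-bis(methoxymethoxy)-3-(3-methylbut-2-en-1-yl)-6-[(triisopropylsilyl)oxy]benzaldehyde F7. TBAF/AcOH (THF, 0 °C) removes the silyl group to return 7.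

**Further compounds**
F1 | step 4 | racemic cis-4-methoxy-5,7-bis(methoxymethoxy)-2-(4-methoxyphenyl)-6-(3-methylbut-2-en-1-yl)chromane (both enantiomers written) | COc1ccc([C@@H]2C[C@H](OC)c3c(cc(OCOC)c(CC=C(C)C)c3OCOC)O2)cc1.COc1ccc([C@H]2C[C@@H](OC)c3c(cc(OCOC)c(CC=C(C)C)c3OCOC)O2)cc1
F2 | step 4 | racemic 5,7-bis(methoxymethoxy)-2-(4-methoxyphenyl)-6-(3-methylbut-2-en-1-yl)chroman-4-one (both enantiomers written) | COc1ccc([C@@H]2CC(=O)c3c(cc(OCOC)c(CC=C(C)C)c3OCOC)O2)cc1.COc1ccc([C@H]2CC(=O)c3c(cc(OCOC)c(CC=C(C)C)c3OCOC)O2)cc1
F3 | step 4 | (2R,4R)-5,7-bis(methoxymethoxy)-2-(4-methoxyphenyl)-6-(3-methylbut-2-en-1-yl)chroman-4-ol | COc1ccc([C@H]2C[C@@H](O)c3c(cc(OCOC)c(CC=C(C)C)c3OCOC)O2)cc1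
F4 | step 5 | (2S)-5,7-bis(methoxymethoxy)-2-(4-methoxyphenyl)-6-(3-methylbut-2-en-1-yl)chroman-4-ol (C4 epimer mixture) | COc1ccc([C@@H]2CC(O)c3c(cc(OCOC)c(CC=C(C)C)c3OCOC)O2)cc1
F5 | step 3 | 2,4-bis(methoxymethoxy)-6-[(triisopropylsilyl)oxy]benzaldehyde | O=Cc1c(O[Si](C(C)C)(C(C)C)C(C)C)cc(OCOC)cc1OCOC
F6 | step 3 | 3-iodo-2,4-bis(methoxymethoxy)-6-[(triisopropylsilyl)oxy]benzaldehyde | O=Cc1c(O[Si](C(C)C)(C(C)C)C(C)C)cc(OCOC)c(I)c1OCOC
F7 | step 3 | 2,4-bis(methoxymethoxy)-3-(3-methylbut-2-en-1-yl)-6-[(triisopropylsilyl)oxy]benzaldehyde | O=Cc1c(O[Si](C(C)C)(C(C)C)C(C)C)cc(OCOC)c(CC=C(C)C)c1OCOC
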